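## The problem

The target is a trans-fused hydrindane (octahydroindene numbering C1–C7a; C14 is the carbinol carbon of the C3 arm): its cyclopentanone carries an acyloxy group at C1, the ketone at C2 and a 1-acetoxyethyl arm at C3, and its cyclohexane carries an isopropyl group at C4, an axial allylic ester at C6 and a methylidene at C7. Eight stereocentres have to be set (C1, C3, C3a, C4, C6, C7a, C14 and the α-carbon of the 2-methylbutanoate), together with the E geometry of the 3-methylpent-2-enoate. The trans ring fusion cannot be left to equilibration, because a hydrindane with a carbonyl next to the fusion (as arises at C7 on the way) drifts towards the cis isomer; it has to come from a kinetically controlled ring-forming event. C4 can direct C3a and C7a if the six-membered ring closes through a chair with the isopropyl group equatorial; C3 lies next to a carbonyl and can be left to thermodynamics, C1 is best taken from the chiral pool, and C14 and C6 need reagent or stereoelectronic control. Three different esters mean that three hydroxyl groups must be released one at a time. The β-acetoxy ketone eliminates with base, the α-acyloxy ketone can epimerise at C1, and the allylic ester beside the exocyclic alkene does not tolerate strong acid. The enabling feature is that the bonds C7–C7a and C3–C3a flank the trans fusion and C3 bears a two-carbon arm at the acetyl oxidation level, which is the imprint of a cation that starts at C7, crosses an (E)-alkene (C7a=C3a) and ends in a but-2-ynyl group.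

## Retrosynthesis

**Acyl–oxygen bonds.** Target 42 is cut at the C1 ester to hydroxy ketone 40 and (R)-2-methylbutanoic acid 41, and 40 is traced through silyl ether 39 to allylic alcohol 34 and acid 38. The 2-methylbutanoate goes on last so that the epimerisable α-acyloxy ketone exists for one step only. The enoate precedes it because the C6 hydroxyl is the only free one in 34. The forward couplings must run without strong base.

**C6–O bond.** 34 comes from 33 by allylic C–H oxidation. Carrying a C6 oxygen through the cyclisation instead would put an electron-withdrawing group next to the initiating carbonyl and add a stereocentre to control. The forward reaction must choose the ring methylene over the C7a methine and deliver oxygen axially.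

**C14 carbinol.** Acetate 33 comes from alcohol 32, and 32 from the 1,3-diketone 31 by reduction of the acetyl carbonyl. The diketone distinguishes by itself the oxygen that stays a ketone (C2) from the one that becomes the acetate (C14), so no protecting group is spent on that difference. The reduction must be face-selective on a hindered methyl ketone and must leave the ring carbonyl alone.

**C7 methylidene.** 31 comes from triketone 29 by methylenation, and 29 from diol 28 and silyl ether 27 by oxidation at C7 and C2. The 1,3-diketone masks itself as its enolate during the olefination. The C7 carbinol configuration from the cyclisation is deliberately erased.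

**C7–C7a and C3–C3a (key disconnection).** 27 is opened to the acyclic enyne aldehyde 25. Both rings and four stereocentres disappear, and the whole carbon skeleton including the arm is reduced to one chain with three stereocentres. Cuts at C3a–C7a (cycloaddition) or C2–C3a (ring expansion) leave more oxidation work for later. The forward step needs an aldehyde-initiated cation relay across a 1,2-disubstituted alkene into an alkyne.

**C7 aldehyde and the alkyne.** 25 comes from alcohol 24, and 24 from terminal alkene 22, whose vinyl group is a masked aldehyde. Methylalkyne 22 comes from dibromoalkene 20, aldehyde 19, alcohol 18 and diene 17, so the alkyne carbon C3 is the former primary carbinol carbon. The forward hydroboration must pick the monosubstituted alkene over the hindered internal alkene and the internal alkyne.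

**C3a=C7a alkene.** 17 is cut to sulfone 10 and aldehyde 15. In this polarity the sulfone stereocentre is β to the carbanion and cannot epimerise; a sulfone on the oxygenated fragment would eliminate its β-silyloxy group. The forward olefination must be E-selective.

**Oxygenated fragment.** 15 is traced through ester 14, diol 13 and mono-silyl ether 12 to diethyl D-tartrate 11. Monosilylation followed by hydroxyl-directed reduction distinguishes both hydroxyls and both termini of the C2-symmetric diester in two steps. The silyl-protected carbinol becomes C1 and the carbinol freed next to the new primary alcohol becomes C2.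

**Isopropyl fragment.** Sulfone 10 comes from sulfide 9, alcohol 7 and thiol 8; 7 from imide 6; and 6 from imide 3 and allyl bromide 4, with 3 made from auxiliary 1 and acid chloride 2. The auxiliary-controlled allylation sets C4, the one stereocentre that later steers the ring fusion.

**Enoic acid.** Acid 38 comes from ester 37 and ethyl but-2-ynoate 35 by syn-carbocupration, which fixes the E geometry.

## Roads not taken

**Alternative 1:** A sesquiterpene cyclase would fold (2Z,6E)-farnesyl diphosphate A1 into γ-cadinene A2. The cut is at C3a–C4 and C3a–C7a of the target. The step sets C3a, C7a and C4 and leaves the C7 methylidene, all from a fermentable feedstock, and no chemical route matches this step economy for the carbon skeleton. The weakness is everything after it: A2 is a decalin hydrocarbon, so a pinacol-type contraction of its cyclohexene to the cyclopentane is still needed. The oxygens at C1, C2 and C6 would then have to be introduced by C–H oxidation on an unfunctionalised skeleton with no handle for regio- or stereocontrol. A cyclase delivering this enantiomer in useful amounts is also not assured. The chosen plan is far longer to the skeleton, but it arrives with C1, C2, C7 and C14 already oxygenated at defined positions.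

**Alternative 2:** A Lewis acid would open the cis-epoxide of the tertiary cyclobutanol A3 and shift C3a from C2 to C3, giving the hydrindanone A4. The cut is C3–C3a, with C2–C3a sacrificed. The merit is real: C3 is set by inversion and C14 by retention, so the hydroxyethyl arm and ketone arrive with defined configuration and no enzyme or chiral reductant is needed. On that point it is better than the chosen plan. Against it, A3 is a trans-fused bicyclo[4.2.0]octane that must come from a regio- and face-selective enone–alkene photocycloaddition, and migration of C1 in place of C3a would give the wrong ketone. A4 also carries no oxygen at C1, so C1 would have to be oxygenated by enolising the C2 ketone away from C3, where the β-oxygen invites elimination. The chosen plan takes the C1 oxygen from tartrate and pays for it with the longer fragment synthesis.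

**Alternative 3:** An intramolecular Diels–Alder reaction of the enal–dienyl acetate triene A5, under Me2AlCl or iminium catalysis, would give the hexahydroindene A6. The cut is C3a–C7a and C6–C7. The reaction type is well precedented for trans-hydrindanes, and it installs the C6 oxygen with its configuration in the ring-forming step. This is a clear advantage over the late allylic oxidation of the chosen plan. The price comes afterwards: the C7 formyl group must be turned into the methylidene in several steps, and the C4=C5 alkene must be hydrogenated face-selectively to set C4 next to a hydrogenolysis-prone allylic acetate. C1 is again a bare methylene, the C6 acetate must be exchanged for the enoate, and A5 with its labile dienyl acetate needs its own stereocontrolled synthesis. The chosen plan fixes C4 before cyclisation and needs only one late C–H oxidation, at the cost of a key step without direct precedent.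

Key step: step 17

Conventions: β is the face of H-3a and α the face of H-7a; "trans-hydrindane" means 3aβ-H, 7aα-H; the SMILES in the compound list fix the absolute configuration. Assumption: (R)-2-methylbutanoic acid 41 is bought as the single enantiomer.

## Route

Step 1
Reactants: 1 (4R)-4-benzyl-1,3-oxazolidin-2-one; 2 3-methylbutanoyl chloride
Product: 3 (4R)-4-benzyl-3-(3-methylbutanoyl)-1,3-oxazolidin-2-one
Conditions: Et3N, DMAP (cat.), CH2Cl2, 0 °C → rt
Reagents that add atoms: none
Why: N-acylation of the oxazolidinone by the acid chloride under amine/DMAP catalysis; no stereocentre is formed.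

Step 2
Reactants: 3 (4R)-4-benzyl-3-(3-methylbutanoyl)-1,3-oxazolidin-2-one; 4 allyl bromide
Product: 6 (4R)-4-benzyl-3-[(2R)-2-isopropylpent-4-enoyl]-1,3-oxazolidin-2-one, via sodium enolate 5 (not isolated)
Conditions: NaN(SiMe3)2, THF, −78 °C; then 4, −78 → −40 °C
Reagents that add atoms: none
Why: Evans alkylation: the chelated (Z)-enolate is allylated on the face opposite the benzyl group, which for the (R)-auxiliary gives the (2R)-centre that becomes C4.

Step 3
Reactants: 6 (4R)-4-benzyl-3-[(2R)-2-isopropylpent-4-enoyl]-1,3-oxazolidin-2-one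
Product: 7 (2R)-2-isopropylpent-4-en-1-ol
Conditions: LiBH4, MeOH (1 equiv), Et2O, 0 °C
Reagents that add atoms: none
Why: Reductive cleavage of the imide at the exocyclic carbonyl; no enolisation occurs, so the new centre is kept and the auxiliary is recovered.

Step 4
Reactants: 7 (2R)-2-isopropylpent-4-en-1-ol; 8 1-phenyl-1H-tetrazole-5-thiol
Product: 9 5-{[(2R)-2-isopropylpent-4-en-1-yl]sulfanyl}-1-phenyl-1H-tetrazole
Conditions: PPh3, DIAD, THF, 0 °C → rt
Reagents that add atoms: none
Why: Mitsunobu thioetherification of a primary alcohol with the acidic thiol; the stereocentre is β to the reacting carbon and untouched.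

Step 5
Reactants: 9 5-{[(2R)-2-isopropylpent-4-en-1-yl]sulfanyl}-1-phenyl-1H-tetrazole
Product: 10 5-{[(2R)-2-isopropylpent-4-en-1-yl]sulfonyl}-1-phenyl-1H-tetrazole
Conditions: (NH4)6Mo7O24·4H2O (cat.), 30% aq. H2O2, EtOH, 0 °C → rt
Reagents that add atoms: hydrogen peroxide, OO
Why: Molybdate-catalysed peroxide oxidation of the sulfide to the sulfone; an isolated terminal alkene is inert under these conditions.

Step 6
Reactants: 11 diethyl D-tartrate
Product: 12 diethyl (2S,3S)-2-hydroxy-3-[(triisopropylsilyl)oxy]butanedioate
Conditions: i-Pr3SiOTf (1.0 equiv), 2,6-lutidine, CH2Cl2, −78 → 0 °C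
Reagents that add atoms: triisopropylsilyl trifluoromethanesulfonate, CC(C)[Si](OS(=O)(=O)C(F)(F)F)(C(C)C)C(C)C
Why: Monosilylation of a C2-symmetric diol can give only one mono-ether, and the first bulky silyl group shields the neighbouring hydroxyl against a second silylation; this oxygen becomes O1.

Step 7
Reactants: 12 diethyl (2S,3S)-2-hydroxy-3-[(triisopropylsilyl)oxy]butanedioate
Product: 13 ethyl (2S,3R)-3,4-dihydroxy-2-[(triisopropylsilyl)oxy]butanoate
Conditions: BH3·SMe2 (1.05 equiv), NaBH4 (5 mol%), THF, 0 °C → rt; MeOH quench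
Reagents that add atoms: none
Why: Hydroxyl-directed borane reduction: the alkoxyborane formed at the free hydroxyl delivers hydride through a five-membered chelate to the adjacent ester only, so the ester next to the silyl ether survives. The crude diol is silylated at once to forestall lactonisation.

Step 8
Reactants: 13 ethyl (2S,3R)-3,4-dihydroxy-2-[(triisopropylsilyl)oxy]butanoate
Product: 14 ethyl (2S,3R)-3,4-bis[(tert-butyldimethylsilyl)oxy]-2-[(triisopropylsilyl)oxy]butanoate
Conditions: t-BuMe2SiOTf (2.4 equiv), 2,6-lutidine, CH2Cl2, −78 → 0 °C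
Reagents that add atoms: tert-butyldimethylsilyl trifluoromethanesulfonate, CC(C)(C)[Si](C)(C)OS(=O)(=O)C(F)(F)F
Why: Exhaustive silylation with the silyl triflate; the secondary ether becomes O2 and is marked as the more labile of the two ring oxygens.

Step 9
Reactants: 14 ethyl (2S,3R)-3,4-bis[(tert-butyldimethylsilyl)oxy]-2-[(triisopropylsilyl)oxy]butanoate
Product: 15 (2S,3R)-3,4-bis[(tert-butyldimethylsilyl)oxy]-2-[(triisopropylsilyl)oxy]butanal
Conditions: i-Bu2AlH (1.1 equiv), CH2Cl2, −78 °C; aq. KNaC4H4O6 work-up
Reagents that add atoms: none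
Why: Partial reduction of an α-silyloxy ester: the aluminium hemiacetal is stable at −78 °C and releases the aldehyde only on work-up. The aldehyde is used directly to avoid epimerisation.

Step 10
Reactants: 10 5-{[(2R)-2-isopropylpent-4-en-1-yl]sulfonyl}-1-phenyl-1H-tetrazole; 15 (2S,3R)-3,4-bis[(tert-butyldimethylsilyl)oxy]-2-[(triisopropylsilyl)oxy]butanal
Product: 17 (4R,5E,7R,8R)-8,9-bis[(tert-butyldimethylsilyl)oxy]-4-isopropyl-7-[(triisopropylsilyl)oxy]nona-1,5-diene, via potassium sulfonyl carbanion 16 (not isolated)
Conditions: KN(SiMe3)2, DME, −60 °C; then 15, −60 °C → rt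
Reagents that add atoms: none
Why: Julia–Kocienski olefination: addition, Smiles rearrangement and loss of SO2 and the tetrazolate give the alkene, and the potassium counter-ion in DME favours the (E)-isomer. The sulfone stereocentre is β to the carbanion and cannot epimerise.

Step 11
Reactants: 17 (4R,5E,7R,8R)-8,9-bis[(tert-butyldimethylsilyl)oxy]-4-isopropyl-7-[(triisopropylsilyl)oxy]nona-1,5-diene
Product: 18 (2R,3R,4E,6R)-2-[(tert-butyldimethylsilyl)oxy]-6-isopropyl-3-[(triisopropylsilyl)oxy]nona-4,8-dien-1-ol
Conditions: HF·pyridine, pyridine, THF, 0 °C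
Reagents that add atoms: none
Why: Buffered HF·pyridine cleaves a primary tert-butyldimethylsilyl ether much faster than the secondary silyl ethers.

Step 12
Reactants: 18 (2R,3R,4E,6R)-2-[(tert-butyldimethylsilyl)oxy]-6-isopropyl-3-[(triisopropylsilyl)oxy]nona-4,8-dien-1-ol
Product: 19 (2S,3R,4E,6R)-2-[(tert-butyldimethylsilyl)oxy]-6-isopropyl-3-[(triisopropylsilyl)oxy]nona-4,8-dienal
Conditions: Dess–Martin periodinane, NaHCO3, CH2Cl2, 0 °C → rt
Reagents that add atoms: none
Why: Dess–Martin oxidation under buffered conditions, which do not epimerise the α-silyloxy aldehyde.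

Step 13
Reactants: 19 (2S,3R,4E,6R)-2-[(tert-butyldimethylsilyl)oxy]-6-isopropyl-3-[(triisopropylsilyl)oxy]nona-4,8-dienal
Product: 20 (3R,4R,5E,7R)-1,1-dibromo-3-[(tert-butyldimethylsilyl)oxy]-7-isopropyl-4-[(triisopropylsilyl)oxy]deca-1,5,9-triene
Conditions: CBr4, PPh3, Et3N, CH2Cl2, 0 °C
Reagents that add atoms: carbon tetrabromide, BrC(Br)(Br)Br
Why: First stage of the Corey–Fuchs homologation (Wittig-type dibromoolefination); the amine buffers HBr so that the silyl ethers survive.

Step 14
Reactants: 20 (3R,4R,5E,7R)-1,1-dibromo-3-[(tert-butyldimethylsilyl)oxy]-7-isopropyl-4-[(triisopropylsilyl)oxy]deca-1,5,9-triene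
Product: 22 (4R,5E,7R,8R)-8-[(tert-butyldimethylsilyl)oxy]-4-isopropyl-7-[(triisopropylsilyl)oxy]undeca-1,5-dien-9-yne, via lithium acetylide 21 (not isolated)
Conditions: n-BuLi (2.1 equiv), THF, −78 °C; then MeI, −78 °C → rt
Reagents that add atoms: iodomethane, CI
Why: Second stage of the Corey–Fuchs sequence: elimination and bromine–lithium exchange give the acetylide, which is C-methylated to the methylacetylene terminator.

Step 15
Reactants: 22 (4R,5E,7R,8R)-8-[(tert-butyldimethylsilyl)oxy]-4-isopropyl-7-[(triisopropylsilyl)oxy]undeca-1,5-dien-9-yne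
Product: 24 (4R,5E,7R,8R)-8-[(tert-butyldimethylsilyl)oxy]-4-isopropyl-7-[(triisopropylsilyl)oxy]undec-5-en-9-yn-1-ol, via alkylborane 23 (not isolated)
Conditions: 9-BBN, THF, 0 °C → rt; then NaOH, 30% aq. H2O2, 0 °C → rt
Reagents that add atoms: hydrogen peroxide, OO
Why: Anti-Markovnikov hydroboration–oxidation: 9-BBN adds to the monosubstituted alkene far faster than to the doubly branched (E)-alkene or the hindered internal alkyne.

Step 16
Reactants: 24 (4R,5E,7R,8R)-8-[(tert-butyldimethylsilyl)oxy]-4-isopropyl-7-[(triisopropylsilyl)oxy]undec-5-en-9-yn-1-ol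
Product: 25 (4R,5E,7R,8R)-8-[(tert-butyldimethylsilyl)oxy]-4-isopropyl-7-[(triisopropylsilyl)oxy]undec-5-en-9-ynal
Conditions: Dess–Martin periodinane, NaHCO3, CH2Cl2, 0 °C → rt
Reagents that add atoms: none
Why: Dess–Martin oxidation of the primary alcohol to the initiating aldehyde under neutral conditions.

Step 17
Reactants: 25 (4R,5E,7R,8R)-8-[(tert-butyldimethylsilyl)oxy]-4-isopropyl-7-[(triisopropylsilyl)oxy]undec-5-en-9-ynal
Product: 27 3β-acetyl-2α-(tert-butyldimethylsilyloxy)-4β-isopropyl-1β-(triisopropylsilyloxy)-trans-hydrindan-7α-ol, via enol carbonate 26 (not isolated)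
Conditions: MeAlCl2 (2.5 equiv), ethylene carbonate (10 equiv), CH2Cl2, −78 → −40 °C; then K2CO3, MeOH–H2O, 0 °C → rt
Reagents that add atoms: ethylene carbonate, O=C1OCCO1
Why: Proposed new method: MeAlCl2 binds the aldehyde oxygen and the (E)-alkene attacks C7 through C7a in a chair with the C4 isopropyl group equatorial, closing the six-membered ring 6-endo-trig, while the charge that builds at C3a is taken up by the alkyne through C3 (5-exo-dig) antiperiplanar to the new C7–C7a bond. The linear vinyl cation at C14 is captured by ethylene carbonate and emerges on aqueous quench as enol carbonate 26, which the carbonate–methanol work-up cleaves to the methyl ketone. The closest known reaction type is the acetal- or allyl-cation-initiated cation–olefin bicyclisation ending on a methylacetylene, which gives trans-hydrindanes bearing an acetyl group, together with alkylaluminium-halide-promoted aldehyde–olefin cyclisations; what has not been shown is an aldehyde initiator with a 1,2-disubstituted relay alkene and two silyloxy groups in the tether. C7a and C3a follow from the alkene face chosen by C4 and from anti addition across the (E)-alkene, which gives the trans fusion; C3 is settled thermodynamically during the basic work-up with the acetyl group trans to both neighbours; C7 is expected with equatorial oxygen but is oxidised in step 19. The step needs alkyne capture to outrun 1,2-hydride shift from C4 (whose axial C–H is aligned with the orbital developing at C3a), ene-type proton loss and chloride return: what the substrate offers is that C3 is held within bonding distance of C3a by the two-atom tether from C7a, so that the second bond can form in concert with the attack on the aldehyde and little charge need build up at C3a, and that each oxygen sits on the carbon next to a nucleophilic terminus, so that both cations form one carbon further from oxygen. The bulky trans-vicinal silyl ethers prefer a diaxial-like arrangement on the forming cyclopentane, which puts the C1 silyloxy group on the face of C7 as the target requires and shields the ether oxygens from adding to C3a.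

Step 18
Reactants: 27 3β-acetyl-2α-(tert-butyldimethylsilyloxy)-4β-isopropyl-1β-(triisopropylsilyloxy)-trans-hydrindan-7α-ol
Product: 28 3β-acetyl-4β-isopropyl-1β-(triisopropylsilyloxy)-trans-hydrindane-2α,7α-diol
Conditions: HF·pyridine, pyridine, THF, 0 °C → rt
Reagents that add atoms: none
Why: The secondary tert-butyldimethylsilyl ether is cleaved while the bulkier triisopropylsilyl ether survives; acidic fluoride avoids E1cB loss of the β-oxygen from the acetyl ketone.

Step 19
Reactants: 28 3β-acetyl-4β-isopropyl-1β-(triisopropylsilyloxy)-trans-hydrindane-2α,7α-diol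
Product: 29 3-acetyl-4β-isopropyl-1β-(triisopropylsilyloxy)-trans-hydrindane-2,7-dione
Conditions: Dess–Martin periodinane (2.5 equiv), NaHCO3, CH2Cl2, 0 °C → rt
Reagents that add atoms: none
Why: Dess–Martin oxidation of both secondary carbinols under neutral conditions, which spare C7a; the 2-acyl ketone is largely enolised, so C3 is labile until step 21.

Step 20
Reactants: 29 3-acetyl-4β-isopropyl-1β-(triisopropylsilyloxy)-trans-hydrindane-2,7-dione
Product: 31 3-acetyl-4β-isopropyl-7-methylidene-1β-(triisopropylsilyloxy)-trans-hydrindan-2-one, via potassium enolate 30 (not isolated)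
Conditions: Ph3PCH3Br, KOt-Bu, THF, 0 °C; then 29, 0 °C → rt; aq. NH4Cl
Reagents that add atoms: methyltriphenylphosphonium bromide, C[P+](c1ccccc1)(c1ccccc1)c1ccccc1.[Br-]
Why: Wittig methylenation: the first equivalent of ylide turns the acidic 1,3-diketone into its delocalised enolate, which does not react with the ylide, so only the C7 ketone is olefinated; low temperature limits enolisation of C7 towards C7a.

Step 21
Reactants: 31 3-acetyl-4β-isopropyl-7-methylidene-1β-(triisopropylsilyloxy)-trans-hydrindan-2-one
Product: 32 3β-[(1S)-1-hydroxyethyl]-4β-isopropyl-7-methylidene-1β-(triisopropylsilyloxy)-trans-hydrindan-2-one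
Conditions: ketoreductase (Re-face-selective, from a commercial panel), NADP+ (cat.), i-PrOH (10% v/v), phosphate buffer pH 7.0, 30 °C
Reagents that add atoms: none
Why: Enzymatic ketone reduction: ketoreductases accept methyl ketones with one bulky substituent and deliver hydride to one face, here the Re face, which gives (14S); the ring carbonyl, flanked by C1 and C3, is not a substrate. C3 is labile in 31, so the reduction is a dynamic kinetic resolution, and the 3β arm (trans to the C3a–C4 bond) is also the thermodynamic arrangement next to the C2 ketone.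

Step 22
Reactants: 32 3β-[(1S)-1-hydroxyethyl]-4β-isopropyl-7-methylidene-1β-(triisopropylsilyloxy)-trans-hydrindan-2-one
Product: 33 3β-[(1S)-1-acetoxyethyl]-4β-isopropyl-7-methylidene-1β-(triisopropylsilyloxy)-trans-hydrindan-2-one
Conditions: Ac2O, pyridine, DMAP (cat.), CH2Cl2, 0 °C
Reagents that add atoms: acetic anhydride, CC(=O)OC(C)=O
Why: Acetylation of the only free hydroxyl; pyridine at 0 °C is too weak a base to eliminate the β-acetoxy ketone.

Step 23
Reactants: 33 3β-[(1S)-1-acetoxyethyl]-4β-isopropyl-7-methylidene-1β-(triisopropylsilyloxy)-trans-hydrindan-2-one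
Product: 34 3β-[(1S)-1-acetoxyethyl]-6α-hydroxy-4β-isopropyl-7-methylidene-1β-(triisopropylsilyloxy)-trans-hydrindan-2-one
Conditions: SeO2 (0.5 equiv), t-BuOOH, CH2Cl2, 0 °C → rt
Reagents that add atoms: tert-butyl hydroperoxide, CC(C)(C)OO; selenium dioxide, O=[Se]=O
Why: Allylic oxidation by ene reaction and [2,3]-sigmatropic shift: 1,1-disubstituted alkenes are attacked at the ring methylene in preference to the methine (C7a), the axial H-6 is the one aligned with the π-system, and the [2,3] shift returns oxygen axially to C6 (the α face) with the alkene restored in the exocyclic position.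

Step 24
Reactants: 35 ethyl but-2-ynoate
Product: 37 ethyl (2E)-3-methylpent-2-enoate, via alkenylcopper 36 (not isolated)
Conditions: EtMgBr, CuBr·SMe2, THF, −78 °C; then 35, −78 °C; MeOH, −78 °C
Reagents that add atoms: ethylmagnesium bromide, CC[Mg]Br
Why: Syn-carbocupration of the ynoate places ethyl and copper on the same side; protonation at −78 °C with retention leaves ethyl trans to the ester, which is the (E)-isomer.

Step 25
Reactants: 37 ethyl (2E)-3-methylpent-2-enoate
Product: 38 (2E)-3-methylpent-2-enoic acid
Conditions: LiOH·H2O, THF–MeOH–H2O, rt; then aq. HCl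
Reagents that add atoms: lithium hydroxide, [Li+].[OH-]
Why: Saponification of the conjugated ester; the trisubstituted alkene keeps its geometry under mild hydroxide.

Step 26
Reactants: 34 3β-[(1S)-1-acetoxyethyl]-6α-hydroxy-4β-isopropyl-7-methylidene-1β-(triisopropylsilyloxy)-trans-hydrindan-2-one; 38 (2E)-3-methylpent-2-enoic acid
Product: 39 3β-[(1S)-1-acetoxyethyl]-4β-isopropyl-7-methylidene-2-oxo-1β-(triisopropylsilyloxy)-trans-hydrindan-6α-yl (2E)-3-methylpent-2-enoate
Conditions: EDC·HCl, DMAP, CH2Cl2, 0 °C → rt
Reagents that add atoms: none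
Why: Steglich esterification of the only free hydroxyl; without amine base the acid is not deprotonated at its γ-position, so neither deconjugation nor E/Z scrambling through a vinylketene is expected.

Step 27
Reactants: 39 3β-[(1S)-1-acetoxyethyl]-4β-isopropyl-7-methylidene-2-oxo-1β-(triisopropylsilyloxy)-trans-hydrindan-6α-yl (2E)-3-methylpent-2-enoate
Product: 40 3β-[(1S)-1-acetoxyethyl]-1β-hydroxy-4β-isopropyl-7-methylidene-2-oxo-trans-hydrindan-6α-yl (2E)-3-methylpent-2-enoate
Conditions: HF·pyridine, THF, 0 °C → rt
Reagents that add atoms: none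
Why: Acidic fluoride removes the triisopropylsilyl ether; basic fluoride sources are avoided because they would eliminate the β-acetoxy ketone.

Step 28
Reactants: 40 3β-[(1S)-1-acetoxyethyl]-1β-hydroxy-4β-isopropyl-7-methylidene-2-oxo-trans-hydrindan-6α-yl (2E)-3-methylpent-2-enoate; 41 (2R)-2-methylbutanoic acid
Product: 42 (1R,3R,3aR,4R,6S,7aS)-3-[(1S)-1-acetoxyethyl]-6-{[(2E)-3-methylpent-2-enoyl]oxy}-7-methylidene-2-oxo-4-(propan-2-yl)octahydro-1H-inden-1-yl (2R)-2-methylbutanoate
Conditions: EDC·HCl, DMAP, CH2Cl2, 0 °C → rt
Reagents that add atoms: none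
Why: Steglich esterification of the α-hydroxy ketone; acylation at oxygen does not touch C1, and an α-alkyl acid without an activating heteroatom keeps its configuration under carbodiimide/DMAP.

## Compound list

1 | (4R)-4-benzyl-1,3-oxazolidin-2-one | O=C1N[C@H](Cc2ccccc2)CO1 | starting material
2 | 3-methylbutanoyl chloride | CC(C)CC(Cl)=O | starting material
3 | (4R)-4-benzyl-3-(3-methylbutanoyl)-1,3-oxazolidin-2-one | CC(C)CC(=O)N1[C@H](Cc2ccccc2)COC1=O | intermediate
4 | allyl bromide | C=CCBr | starting material
5 | sodium (Z)-enolate of 3 | CC(C)/C=C(\[O-])N1[C@H](Cc2ccccc2)COC1=O.[Na+] | intermediate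
6 | (4R)-4-benzyl-3-[(2R)-2-isopropylpent-4-enoyl]-1,3-oxazolidin-2-one | C=CC[C@H](C(C)C)C(=O)N1[C@H](Cc2ccccc2)COC1=O | intermediate
7 | (2R)-2-isopropylpent-4-en-1-ol | C=CC[C@H](C(C)C)CO | intermediate
8 | 1-phenyl-1H-tetrazole-5-thiol | Sc1nnnn1-c1ccccc1 | starting material
9 | 5-{[(2R)-2-isopropylpent-4-en-1-yl]sulfanyl}-1-phenyl-1H-tetrazole | C=CC[C@H](C(C)C)CSc1nnnn1-c1ccccc1 | intermediate
10 | 5-{[(2R)-2-isopropylpent-4-en-1-yl]sulfonyl}-1-phenyl-1H-tetrazole | C=CC[C@H](C(C)C)CS(=O)(=O)c1nnnn1-c1ccccc1 | intermediate
11 | diethyl D-tartrate, (2S,3S) | CCOC(=O)[C@@H](O)[C@H](O)C(=O)OCC | starting material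
12 | diethyl (2S,3S)-2-hydroxy-3-[(triisopropylsilyl)oxy]butanedioate | CCOC(=O)[C@@H](O)[C@H](O[Si](C(C)C)(C(C)C)C(C)C)C(=O)OCC | intermediate
13 | ethyl (2S,3R)-3,4-dihydroxy-2-[(triisopropylsilyl)oxy]butanoate | CCOC(=O)[C@@H](O[Si](C(C)C)(C(C)C)C(C)C)[C@H](O)CO | intermediate
14 | ethyl (2S,3R)-3,4-bis[(tert-butyldimethylsilyl)oxy]-2-[(triisopropylsilyl)oxy]butanoate | CCOC(=O)[C@@H](O[Si](C(C)C)(C(C)C)C(C)C)[C@H](O[Si](C)(C)C(C)(C)C)CO[Si](C)(C)C(C)(C)C | intermediate
15 | (2S,3R)-3,4-bis[(tert-butyldimethylsilyl)oxy]-2-[(triisopropylsilyl)oxy]butanal | O=C[C@@H](O[Si](C(C)C)(C(C)C)C(C)C)[C@H](O[Si](C)(C)C(C)(C)C)CO[Si](C)(C)C(C)(C)C | intermediate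
16 | potassium α-sulfonyl carbanion of 10 | C=CC[C@H](C(C)C)[CH-]S(=O)(=O)c1nnnn1-c1ccccc1.[K+] | intermediate
17 | (4R,5E,7R,8R)-8,9-bis[(tert-butyldimethylsilyl)oxy]-4-isopropyl-7-[(triisopropylsilyl)oxy]nona-1,5-diene | C=CC[C@H](C(C)C)/C=C/[C@@H](O[Si](C(C)C)(C(C)C)C(C)C)[C@H](O[Si](C)(C)C(C)(C)C)CO[Si](C)(C)C(C)(C)C | intermediate
18 | (2R,3R,4E,6R)-2-[(tert-butyldimethylsilyl)oxy]-6-isopropyl-3-[(triisopropylsilyl)oxy]nona-4,8-dien-1-ol | C=CC[C@H](C(C)C)/C=C/[C@@H](O[Si](C(C)C)(C(C)C)C(C)C)[C@H](O[Si](C)(C)C(C)(C)C)CO | intermediate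
19 | (2S,3R,4E,6R)-2-[(tert-butyldimethylsilyl)oxy]-6-isopropyl-3-[(triisopropylsilyl)oxy]nona-4,8-dienal | C=CC[C@H](C(C)C)/C=C/[C@@H](O[Si](C(C)C)(C(C)C)C(C)C)[C@H](O[Si](C)(C)C(C)(C)C)C=O | intermediate
20 | (3R,4R,5E,7R)-1,1-dibromo-3-[(tert-butyldimethylsilyl)oxy]-7-isopropyl-4-[(triisopropylsilyl)oxy]deca-1,5,9-triene | C=CC[C@H](C(C)C)/C=C/[C@@H](O[Si](C(C)C)(C(C)C)C(C)C)[C@H](O[Si](C)(C)C(C)(C)C)C=C(Br)Br | intermediate
21 | lithium acetylide from 20 | C=CC[C@H](C(C)C)/C=C/[C@@H](O[Si](C(C)C)(C(C)C)C(C)C)[C@H](O[Si](C)(C)C(C)(C)C)C#C[Li] | intermediate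
22 | (4R,5E,7R,8R)-8-[(tert-butyldimethylsilyl)oxy]-4-isopropyl-7-[(triisopropylsilyl)oxy]undeca-1,5-dien-9-yne | C=CC[C@H](C(C)C)/C=C/[C@@H](O[Si](C(C)C)(C(C)C)C(C)C)[C@H](O[Si](C)(C)C(C)(C)C)C#CC | intermediate
23 | B-alkyl-9-borabicyclo[3.3.1]nonane from 22 | B1(C2CCCC1CCC2)CCC[C@H](C(C)C)/C=C/[C@@H](O[Si](C(C)C)(C(C)C)C(C)C)[C@H](O[Si](C)(C)C(C)(C)C)C#CC | intermediate
24 | (4R,5E,7R,8R)-8-[(tert-butyldimethylsilyl)oxy]-4-isopropyl-7-[(triisopropylsilyl)oxy]undec-5-en-9-yn-1-ol | OCCC[C@H](C(C)C)/C=C/[C@@H](O[Si](C(C)C)(C(C)C)C(C)C)[C@H](O[Si](C)(C)C(C)(C)C)C#CC | intermediate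
25 | (4R,5E,7R,8R)-8-[(tert-butyldimethylsilyl)oxy]-4-isopropyl-7-[(triisopropylsilyl)oxy]undec-5-en-9-ynal | O=CCC[C@H](C(C)C)/C=C/[C@@H](O[Si](C(C)C)(C(C)C)C(C)C)[C@H](O[Si](C)(C)C(C)(C)C)C#CC | intermediate
26 | 2-hydroxyethyl enol carbonate of 27 (C3=C14 enol, either geometry) | O[C@@H]1[C@@H]2[C@H](C(=C(C)OC(=O)OCCO)[C@@H](O[Si](C)(C)C(C)(C)C)[C@@H]2O[Si](C(C)C)(C(C)C)C(C)C)[C@@H](C(C)C)CC1 | intermediate
27 | 3β-acetyl-2α-(tert-butyldimethylsilyloxy)-4β-isopropyl-1β-(triisopropylsilyloxy)-trans-hydrindan-7α-ol | O[C@@H]1[C@@H]2[C@H]([C@H](C(C)=O)[C@@H](O[Si](C)(C)C(C)(C)C)[C@@H]2O[Si](C(C)C)(C(C)C)C(C)C)[C@@H](C(C)C)CC1 | intermediate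
28 | 3β-acetyl-4β-isopropyl-1β-(triisopropylsilyloxy)-trans-hydrindane-2α,7α-diol | O[C@@H]1[C@@H]2[C@H]([C@H](C(C)=O)[C@@H](O)[C@@H]2O[Si](C(C)C)(C(C)C)C(C)C)[C@@H](C(C)C)CC1 | intermediate
29 | 3-acetyl-4β-isopropyl-1β-(triisopropylsilyloxy)-trans-hydrindane-2,7-dione (enolised; C3 labile, drawn 3β) | O=C1[C@@H]2[C@H]([C@H](C(C)=O)C(=O)[C@@H]2O[Si](C(C)C)(C(C)C)C(C)C)[C@@H](C(C)C)CC1 | intermediate
30 | potassium enolate of 29 | O=C1[C@@H]2[C@H](C(C(C)=O)=C([O-])[C@@H]2O[Si](C(C)C)(C(C)C)C(C)C)[C@@H](C(C)C)CC1.[K+] | intermediate
31 | 3-acetyl-4β-isopropyl-7-methylidene-1β-(triisopropylsilyloxy)-trans-hydrindan-2-one (enolised; C3 labile, drawn 3β) | C=C1[C@@H]2[C@H]([C@H](C(C)=O)C(=O)[C@@H]2O[Si](C(C)C)(C(C)C)C(C)C)[C@@H](C(C)C)CC1 | intermediate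
32 | 3β-[(1S)-1-hydroxyethyl]-4β-isopropyl-7-methylidene-1β-(triisopropylsilyloxy)-trans-hydrindan-2-one | C=C1[C@@H]2[C@H]([C@H]([C@H](C)O)C(=O)[C@@H]2O[Si](C(C)C)(C(C)C)C(C)C)[C@@H](C(C)C)CC1 | intermediate
33 | 3β-[(1S)-1-acetoxyethyl]-4β-isopropyl-7-methylidene-1β-(triisopropylsilyloxy)-trans-hydrindan-2-one | C=C1[C@@H]2[C@H]([C@H]([C@H](C)OC(C)=O)C(=O)[C@@H]2O[Si](C(C)C)(C(C)C)C(C)C)[C@@H](C(C)C)CC1 | intermediate
34 | 3β-[(1S)-1-acetoxyethyl]-6α-hydroxy-4β-isopropyl-7-methylidene-1β-(triisopropylsilyloxy)-trans-hydrindan-2-one | C=C1[C@@H]2[C@H]([C@H]([C@H](C)OC(C)=O)C(=O)[C@@H]2O[Si](C(C)C)(C(C)C)C(C)C)[C@@H](C(C)C)C[C@@H]1O | intermediate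
35 | ethyl but-2-ynoate | CC#CC(=O)OCC | starting material
36 | ethyl (2Z)-2-cuprio-3-methylpent-2-enoate (alkenylcopper) | CC/C(C)=C(\[Cu])C(=O)OCC | intermediate
37 | ethyl (2E)-3-methylpent-2-enoate | CCOC(=O)/C=C(\C)CC | intermediate
38 | (2E)-3-methylpent-2-enoic acid | CC/C(C)=C/C(O)=O | intermediate
39 | 3β-[(1S)-1-acetoxyethyl]-4β-isopropyl-7-methylidene-2-oxo-1β-(triisopropylsilyloxy)-trans-hydrindan-6α-yl (2E)-3-methylpent-2-enoate | C=C1[C@@H]2[C@H]([C@H]([C@H](C)OC(C)=O)C(=O)[C@@H]2O[Si](C(C)C)(C(C)C)C(C)C)[C@@H](C(C)C)C[C@@H]1OC(=O)/C=C(\C)CC | intermediate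
40 | 3β-[(1S)-1-acetoxyethyl]-1β-hydroxy-4β-isopropyl-7-methylidene-2-oxo-trans-hydrindan-6α-yl (2E)-3-methylpent-2-enoate | C=C1[C@@H]2[C@H]([C@H]([C@H](C)OC(C)=O)C(=O)[C@@H]2O)[C@@H](C(C)C)C[C@@H]1OC(=O)/C=C(\C)CC | intermediate
41 | (2R)-2-methylbutanoic acid | CC[C@@H](C)C(O)=O | starting material
42 | (1R,3R,3aR,4R,6S,7aS)-3-[(1S)-1-acetoxyethyl]-6-{[(2E)-3-methylpent-2-enoyl]oxy}-7-methylidene-2-oxo-4-(propan-2-yl)octahydro-1H-inden-1-yl (2R)-2-methylbutanoate (CNP0289166.2) | C=C1[C@@H]2[C@H]([C@H]([C@H](C)OC(C)=O)C(=O)[C@@H]2OC(=O)[C@H](C)CC)[C@@H](C(C)C)C[C@@H]1OC(=O)/C=C(\C)CC | target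

## Step count and least certain steps

Total: 28 steps. Longest linear sequence: 22 steps, from 3-methylbutanoyl chloride 2 (and auxiliary 1) to 42 through steps 1–5, 10–23 and 26–28. The tartrate branch (steps 6–9) joins at step 10, which makes 21 steps from diethyl D-tartrate 11 to 42, and the enoic acid branch (steps 24–25) joins at step 26.

**Step 17 (key step, proposed new method).**
- Risk: the aluminium-bound zwitterion may collapse before the alkyne engages, by 1,2-hydride shift from C4 (stereoelectronically allowed, since the axial C4–H is aligned with the orbital at C3a), ene-type proton loss or chloride return. The relay alkene is only 1,2-disubstituted and is inductively deactivated by the allylic oxygen, and the carbonate trap competes with the aldehyde for the Lewis acid. A second failure mode is loss of a silyl group with ring closure through O2 onto C3a.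
- Fallback (known chemistry; sets out from 25, returns at 27): 25 is converted with (2S,4S)-pentane-2,4-diol (PPTS, MgSO4, CH2Cl2) into the dioxane acetal F1. SnCl4 (CH2Cl2, −78 °C, ethylene carbonate; then K2CO3/MeOH) opens the acetal to a discrete oxocarbenium ion that starts the same bicyclisation and gives the hydroxypentyl ether F2. Dess–Martin oxidation gives the keto ether F3, and K2CO3/MeOH induces β-elimination, which releases the C7 carbinol 27. Acetal-initiated bicyclisations onto methylacetylenes, with this oxidative removal of the diol residue, are established, and the initiator is a stronger, non-zwitterionic cation.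

**Step 20 (Wittig methylenation).**
- Risk: the basic ylide may enolise the hindered C7 ketone towards C7a instead of adding to it. That would lead to epimerisation of the ring fusion to cis or to β-elimination of the C1 silyloxy group.
- Fallback (sets out from 29, returns at 31): 29 is first converted into its potassium enolate (KN(SiMe3)2, 1 equiv). Me3SiCH2Li/CeCl3 (THF, −78 °C), a non-basic nucleophile, then adds to C7 and gives the β-hydroxysilane F4. KH (2 equiv, THF, 0 °C → rt) completes the Peterson olefination to 31.

**Step 21 (enzymatic reduction).**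
- Risk: the enzyme panel may fail to accept the hindered, largely enolised diketone, or may reduce it from the wrong face, so that conversion or C14 selectivity is poor.
- Fallback (sets out from 31, returns at 32): enzyme control is given up for transfer hydrogenation with RuCl(p-cymene)(TsDPEN) in HCO2H/Et3N, a known way to reduce one carbonyl of a 1,3-diketone; the ligand antipode is chosen by trial for (14S). The (14R)-carbinol F5 is separated and oxidised back to 31 with Dess–Martin periodinane, so that material is recycled and 32 is accumulated.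

**Step 23 (allylic oxidation).**
- Risk: oxygen may be delivered equatorially, or the reaction may over-oxidise to the enone or attack the C7a methine, because the axial preference of the [2,3] shift on this crowded ring is an expectation and not a certainty.
- Fallback (sets out from 33, returns at 39): if the equatorial 6β-alcohol F6 is what forms, it is esterified with acid 38 under Mitsunobu conditions (PPh3, DIAD, THF). This inverts C6 and gives the axial ester 39 directly.

## Further compounds

F1 | step 17 | (4S,6S)-4,6-dimethyl-1,3-dioxane acetal of aldehyde 25 | C[C@H]1C[C@H](C)OC(CC[C@H](C(C)C)/C=C/[C@@H](O[Si](C(C)C)(C(C)C)C(C)C)[C@H](O[Si](C)(C)C(C)(C)C)C#CC)O1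
F2 | step 17 | 7α-O-[(2S,4S)-4-hydroxypentan-2-yl] ether of 27 | C[C@H](O)C[C@H](C)O[C@@H]1[C@@H]2[C@H]([C@H](C(C)=O)[C@@H](O[Si](C)(C)C(C)(C)C)[C@@H]2O[Si](C(C)C)(C(C)C)C(C)C)[C@@H](C(C)C)CC1
F3 | step 17 | 7α-O-[(2S)-4-oxopentan-2-yl] ether of 27 | CC(=O)C[C@H](C)O[C@@H]1[C@@H]2[C@H]([C@H](C(C)=O)[C@@H](O[Si](C)(C)C(C)(C)C)[C@@H]2O[Si](C(C)C)(C(C)C)C(C)C)[C@@H](C(C)C)CC1
F4 | step 20 | 3-acetyl-7-hydroxy-4β-isopropyl-1β-(triisopropylsilyloxy)-7-[(trimethylsilyl)methyl]-trans-hydrindan-2-one (C7 configuration open) | C[Si](C)(C)CC1(O)[C@@H]2[C@H]([C@H](C(C)=O)C(=O)[C@@H]2O[Si](C(C)C)(C(C)C)C(C)C)[C@@H](C(C)C)CC1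
F5 | step 21 | 3β-[(1R)-1-hydroxyethyl]-4β-isopropyl-7-methylidene-1β-(triisopropylsilyloxy)-trans-hydrindan-2-one | C=C1[C@@H]2[C@H]([C@H]([C@@H](C)O)C(=O)[C@@H]2O[Si](C(C)C)(C(C)C)C(C)C)[C@@H](C(C)C)CC1
F6 | step 23 | 3β-[(1S)-1-acetoxyethyl]-6β-hydroxy-4β-isopropyl-7-methylidene-1β-(triisopropylsilyloxy)-trans-hydrindan-2-one | C=C1[C@@H]2[C@H]([C@H]([C@H](C)OC(C)=O)C(=O)[C@@H]2O[Si](C(C)C)(C(C)C)C(C)C)[C@@H](C(C)C)C[C@H]1O
A1 | alternative 1 | (2Z,6E)-farnesyl diphosphate | O=P(O)(O)OP(=O)(O)OC/C=C(C)\CC/C=C(C)/CCC=C(C)C
A2 | alternative 1 | γ-cadinene | C=C1[C@@H]2[C@H](C=C(C)CC2)[C@@H](C(C)C)CC1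
A3 | alternative 2 | trans-fused 5-isopropyl-2-methylidene-7-(cis-3-methyloxiran-2-yl)bicyclo[4.2.0]octan-7-ol (carbinol configuration chosen arbitrarily) | C=C1[C@@H]2[C@H]([C@](O)([C@H]3O[C@H]3C)C2)[C@@H](C(C)C)CC1
A4 | alternative 2 | 3β-[(1S)-1-hydroxyethyl]-4β-isopropyl-7-methylidene-trans-hydrindan-2-one | C=C1[C@@H]2[C@H]([C@H]([C@H](C)O)C(=O)C2)[C@@H](C(C)C)CC1
A5 | alternative 3 | (E)-enal–(E,E)-dienyl acetate triene with C2 dioxolane and C3 silyloxyethyl arm | O=C/C=C/CC1(OCCO1)[C@@H]([C@H](C)O[Si](C)(C)C(C)(C)C)/C=C(C(C)C)/C=C/OC(C)=O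
A6 | alternative 3 | trans-fused hexahydroindene with C7 formyl, C6 acetate, C4=C5 alkene, C2 dioxolane and C3 silyloxyethyl arm | O=C[C@@H]1[C@@H]2[C@H]([C@H]([C@H](C)O[Si](C)(C)C(C)(C)C)C3(OCCO3)C2)C(C(C)C)=C[C@@H]1OC(C)=O
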